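The rate constants stand for no real mixture; what happens was integrated by code.

The flask holds 172 times more protic impurity than pre-initiator, while a living end takes free monomer 268 times faster, concentration for concentration, than protic impurity does.

free monomer 0.050 M; protic impurity 0.0500 M; pre-initiator 0.29 mM; time 30 h

    2 living end → dead end (k1 = 9.4 L mol⁻¹ h⁻¹)
    free monomer + living end → monomer in chains + living end, rate k2*[living end]*[free monomer] (k2 = 150 L mol⁻¹ h⁻¹)
    free monomer + initiator → living end + monomer in chains (k3 = 5.6 L mol⁻¹ h⁻¹)
    protic impurity + free monomer → quenched substrate (k4 = 0.56 L mol⁻¹ h⁻¹)
    pre-initiator ⇌ initiator (K5 = 0.14, k5 = 0.051 h⁻¹)

1. average number of monomer units in a chain (chains begun, living or dead) at 30 h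
2. part of the free monomer that has reacted at 30 h

- a doubled species enters its step squared and goes two at a time
- the average divides the monomer in chains by the number of chains begun, living and dead together
- run time (flask): 30 h

A bench rule comes first. Free monomer and protic impurity are charged equal and go one for one, so if the quench ran by itself, the part lost would follow from the constant, the charge and the time:

kct = 0.840

part lost = kct / (1 + kct) = 45.7%

My own reckoning of the part reacted stops there. It counts no propagation and says nothing about chain length.

The border of this rule comes from comparing the two uses of free monomer. Both are first order in free monomer, so c(free monomer) cancels, and they run level at one concentration of living end: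

break-even living end = quench constant × c(protic impurity) / propagation constant = 0.187 mM

This break-even living end is the quantity to watch: below it the quench leads, above it propagation leads. The ratio of the two constants is the selectivity factor. In powers of ten, at the charge:

lg(propagation constant / quench constant) = 2.43

lg(c(protic impurity) / c(pre-initiator)) = 2.24

The whole pre-initiator charge therefore clears the break-even by a factor of 1.55. At the charged protic impurity, 64.4% of that charge must stand as living ends to reach it, and the break-even sinks in proportion as protic impurity is used.

The forecast gives 74 units in a chain and 59% reacted, more than my rule. It counts its chains from this ground: “Initiator therefore sits at a quasi-steady level”.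

The flask gives 73.3 units and 58.5% reacted, both within the margin of the forecast. In this flask at 30.0 h, with 57% of the protic impurity left, the break-even has sunk to 0.106 mM, and the living end at 0.102 mM stands level with it, the quench using free monomer at 1.0 times the rate of propagation. In the neighbour flask read at 2.0 d, 48% of the protic impurity is left, the break-even is 0.0905 mM, and the living end at 0.125 mM stands 1.38 times above it, with 95.0 units in the average chain.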